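**Retrosynthetic overview** (labdane numbering)

- The target is ent-copalol (ent-labda-8(17),13E-dien-15-ol) as its hydrogen malonate. The ester is cut first (Meldrum's acid on the allylic alcohol), then a hydroxyl is put back on C3 (removed in the forward sense by Barton–McCombie deoxygenation).
- Key disconnection: ring A at C4–C5 (gem-dimethyl carbon to ring-fusion CH) and ring B at C9–C10, in one cation–olefin cascade of an acyclic (R)-epoxy trienylsilane. Forward, ring A closes first and ring B second, in the same operation.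
- Enabling feature: the quaternary gem-dimethyl carbon C4 of ring A is bonded to the fusion carbon C5; C5/C10 and C9/C8 trace a head-to-tail 1,5-diene; and the exocyclic methylene carbon on C8 of ring B is allylic to C9, so in the open chain it can carry a silyl group that ends the cascade as the 8(17)-alkene.
- The open chain comes from two geraniol-derived C10 units and a three-carbon silyl linchpin: Shi epoxidation (absolute configuration), Wittig olefination (allylsilane geometry), allylbarium coupling (C6–C7).

Key step: step 12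

Remark on the chemistry: the stereodescriptors of the target are read as (5R,9R,10R), i.e. the ent-labdane series, so the (R)-epoxide is required.

**Route**

Step 1
Reactants: 1 geranyl acetate
Product: 2 (R)-6,7-epoxygeranyl acetate
Conditions: 1,2:4,5-di-O-isopropylidene-β-D-erythro-2,3-hexodiulo-2,6-pyranose (D-fructose-derived Shi ketone, 0.3 equiv), KHSO5 (as 2KHSO5·KHSO4·K2SO4), K2CO3, Bu4NHSO4 (cat.), MeCN/CH2(OMe)2/aq. Na2B4O7 buffer, 0 °C
Reagents that add atoms: potassium peroxymonosulfate KHSO5, [K+].[O-]S(=O)(=O)OO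
Why: Shi asymmetric epoxidation: the electrophilic chiral dioxirane should attack only the electron-rich 6,7-alkene (the 2,3-alkene is deactivated by the allylic acetate) and, through the spiro transition state usual for trisubstituted alkenes, deliver the (R)-epoxide that later fixes the absolute configuration of the decalin.

Step 2
Reactants: 2 (R)-6,7-epoxygeranyl acetate
Product: 3 (R)-6,7-epoxygeraniol
Conditions: K2CO3, MeOH, rt
Reagents that add atoms: none
Why: Base-catalysed transesterification (methanolysis) should remove the acetate without touching the trisubstituted epoxide.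

Step 3
Reactants: 3 (R)-6,7-epoxygeraniol
Product: 5 (R)-6,7-epoxygeranyl bromide, via (R)-6,7-epoxygeranyl mesylate 4 (not isolated)
Conditions: MsCl, Et3N, THF, −45 °C; then LiBr, THF, 0 °C; used crude
Reagents that add atoms: methanesulfonyl chloride, CS(=O)(=O)Cl (ends in intermediate 4); lithium bromide, [Li+].[Br-] (ends in 5)
Why: Mesylation followed by SN2 displacement with bromide at low temperature should give the primary allylic bromide without allylic transposition or epoxide opening.

Step 4
Reactants: 6 ethyl (triphenylphosphoranylidene)acetate (2 equiv); 7 (iodomethyl)trimethylsilane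
Product: 9 ethyl 2-(triphenylphosphoranylidene)-3-(trimethylsilyl)propanoate, via silylmethyl phosphonium iodide 8 (not isolated)
Conditions: EtOAc, reflux; filtration of the precipitated phosphonium salt
Reagents that add atoms: none
Why: C-Alkylation of the stabilised ylide by the reactive α-silyl iodide, followed by transylidation with the second equivalent of 6, should give the α-(silylmethyl) ylide.

Step 5
Reactants: 10 geraniol
Product: 11 geranyl tert-butyldiphenylsilyl ether
Conditions: TBDPSCl, imidazole, CH2Cl2, 0 °C to rt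
Reagents that add atoms: tert-butyl(chloro)diphenylsilane, CC(C)(C)[Si](Cl)(c1ccccc1)c1ccccc1
Why: Standard silylation of the primary allylic alcohol; the TBDPS ether should survive every later step up to the fluoride cleavage.

Step 6
Reactants: 11 geranyl tert-butyldiphenylsilyl ether
Product: 12 6,7-epoxygeranyl tert-butyldiphenylsilyl ether (racemic)
Conditions: mCPBA (1.0 equiv), NaHCO3, CH2Cl2, −20 to 0 °C
Reagents that add atoms: 3-chloroperoxybenzoic acid, OOC(=O)c1cccc(Cl)c1
Why: Prilezhaev epoxidation should be regioselective for the more electron-rich distal alkene; the new stereocentre forms as a racemate, which is irrelevant because it is excised in step 7.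

Step 7
Reactants: 12 6,7-epoxygeranyl tert-butyldiphenylsilyl ether
Product: 13 (4E)-6-[(tert-butyldiphenylsilyl)oxy]-4-methylhex-4-enal
Conditions: H5IO6, THF/H2O, 0 °C
Reagents that add atoms: none
Why: Periodic acid cleavage of the epoxide (via the diol) should excise the terminal three carbons as acetone and leave the aldehyde, whose carbonyl oxygen is the former epoxide oxygen.

Step 8
Reactants: 13 (4E)-6-[(tert-butyldiphenylsilyl)oxy]-4-methylhex-4-enal; 9 ethyl 2-(triphenylphosphoranylidene)-3-(trimethylsilyl)propanoate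
Product: 14 ethyl (2Z,6E)-8-[(tert-butyldiphenylsilyl)oxy]-6-methyl-2-[(trimethylsilyl)methyl]octa-2,6-dienoate
Conditions: toluene, 90 °C
Reagents that add atoms: none
Why: Wittig olefination with an α-substituted stabilised ylide should place the aldehyde-derived chain trans to the ester and therefore cis to CH2SiMe3, the allylsilane geometry that later puts the side chain equatorial at C9.

Step 9
Reactants: 14 ethyl (2Z,6E)-8-[(tert-butyldiphenylsilyl)oxy]-6-methyl-2-[(trimethylsilyl)methyl]octa-2,6-dienoate
Product: 15 (2Z,6E)-8-[(tert-butyldiphenylsilyl)oxy]-6-methyl-2-[(trimethylsilyl)methyl]octa-2,6-dien-1-ol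
Conditions: i-Bu2AlH (2.2 equiv), CH2Cl2, −78 °C; aq. KNaC4H4O6
Reagents that add atoms: none
Why: Hydride reduction of the enoate to the allylic alcohol at low temperature should leave the allylsilane, the silyl ether and the double-bond geometry unchanged.

Step 10
Reactants: 15 (2Z,6E)-8-[(tert-butyldiphenylsilyl)oxy]-6-methyl-2-[(trimethylsilyl)methyl]octa-2,6-dien-1-ol
Product: 17 tert-butyl{[(2E,6E)-8-chloro-3-methyl-7-[(trimethylsilyl)methyl]octa-2,6-dien-1-yl]oxy}diphenylsilane, via allylic mesylate 16 (not isolated)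
Conditions: MsCl, 2,4,6-collidine, LiCl, DMF, 0 °C
Reagents that add atoms: methanesulfonyl chloride, CS(=O)(=O)Cl (ends in intermediate 16); lithium chloride, [Li+].[Cl-] (ends in 17)
Why: Mesylation and SN2 displacement by chloride under buffered conditions should give the primary allylic chloride without SN2′ transposition or protodesilylation (the geometry is unchanged; the descriptor changes only because CH2Cl outranks CH2Si).

Step 11
Reactants: 17 tert-butyl{[(2E,6E)-8-chloro-3-methyl-7-[(trimethylsilyl)methyl]octa-2,6-dien-1-yl]oxy}diphenylsilane; 5 (R)-6,7-epoxygeranyl bromide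
Product: 19 tert-butyl{[(2E,6Z,10E)-13-[(2R)-3,3-dimethyloxiran-2-yl]-3,11-dimethyl-7-[(trimethylsilyl)methyl]trideca-2,6,10-trien-1-yl]oxy}diphenylsilane, via allylbarium chloride 18 (not isolated)
Conditions: activated Ba (from BaI2 and 2 equiv lithium biphenylide LiC12H10, THF, rt); 17, THF, −78 °C; then 5, −78 °C; aq. NH4Cl
Reagents that add atoms: barium diiodide, [Ba+2].[I-].[I-] (its barium ends in intermediate 18)
Why: Allylbarium cross-coupling: the allylic barium reagent should react at its α-carbon with the primary allylic bromide in an SN2 sense at −78 °C (α,α′-selective), joining C7 to C6 with retention of both double-bond geometries and without touching the epoxide.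

Step 12
Reactants: 19 tert-butyl{[(2E,6Z,10E)-13-[(2R)-3,3-dimethyloxiran-2-yl]-3,11-dimethyl-7-[(trimethylsilyl)methyl]trideca-2,6,10-trien-1-yl]oxy}diphenylsilane
Product: 20 (3R,5S,9R,10S,13E)-15-[(tert-butyldiphenylsilyl)oxy]labda-8(17),13-dien-3-ol
Conditions: MeAlCl2 (2 equiv), CH2Cl2, −78 °C; then aq. KNaC4H4O6
Reagents that add atoms: none
Why: MeAlCl2 coordinates the epoxide oxygen, the C4–O bond ionises at the tertiary carbon while the C5=C10 alkene attacks C4 anti to the departing oxygen (bond C4–C5), the resulting C10 cation is captured by C9 of the allylsilane, and the β-silyl cation at C8 loses its silyl group to leave the 8(17)-methylene; the closest known reaction type is the Lewis-acid-promoted epoxy-polyene cyclisation with allylsilane termination. Ring A closes in a 6-endo mode (endo with respect to both the epoxide and the C5=C10 alkene) and ring B in a 6-endo-trig mode, both through a chair–chair transition state. C3 keeps the (R) configuration of the epoxide with its oxygen equatorial; C5 and C10 are set by anti addition across the E-configured C5=C10 alkene (trans ring fusion) on the face dictated by the equatorial C3–O bond; C9 is set by the allylsilane geometry, which places the chain trans to C7 in the equatorial position. The step needs chemoselective activation of the epoxide over protodesilylation, which MeAlCl2 should secure because its Al–C bond scavenges adventitious HCl, and regioselective termination, which the β-silicon effect secures by making loss of silicon from the C8 substituent the only exit from the C8 cation. The distal C13=C14 alkene should stay out because desilylation is faster than a third ring closure and its allylic silyloxy group lowers its nucleophilicity.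

Step 13
Reactants: 20 (3R,5S,9R,10S,13E)-15-[(tert-butyldiphenylsilyl)oxy]labda-8(17),13-dien-3-ol
Product: 21 O-[(3R,5S,9R,10S,13E)-15-[(tert-butyldiphenylsilyl)oxy]labda-8(17),13-dien-3-yl] 1H-imidazole-1-carbothioate
Conditions: 1,1′-thiocarbonyldiimidazole, DMAP (cat.), ClCH2CH2Cl, 80 °C
Reagents that add atoms: 1,1′-thiocarbonyldiimidazole, S=C(n1ccnc1)n1ccnc1
Why: Thioacylation of the hindered equatorial secondary alcohol (first half of the Barton–McCombie deoxygenation); the only other oxygen is protected.

Step 14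
Reactants: 21 O-[(3R,5S,9R,10S,13E)-15-[(tert-butyldiphenylsilyl)oxy]labda-8(17),13-dien-3-yl] 1H-imidazole-1-carbothioate
Product: 22 tert-butyl{[(5R,9R,10R,13E)-labda-8(17),13-dien-15-yl]oxy}diphenylsilane
Conditions: Bu3SnH, AIBN (cat.), toluene, 110 °C
Reagents that add atoms: none
Why: Barton–McCombie radical deoxygenation: the stannyl radical adds to the thiocarbonyl, the C3–O bond fragments and the secondary C3 radical takes hydrogen from Bu3SnH; C3 ceases to be a stereocentre and the remote alkenes should be untouched.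

Step 15
Reactants: 22 tert-butyl{[(5R,9R,10R,13E)-labda-8(17),13-dien-15-yl]oxy}diphenylsilane
Product: 23 ent-copalol [(5R,9R,10R,13E)-labda-8(17),13-dien-15-ol]
Conditions: Bu4NF, THF, rt
Reagents that add atoms: none
Why: Fluoride-mediated desilylation of the TBDPS ether should liberate the primary allylic alcohol without affecting the alkenes.

Step 16
Reactants: 23 ent-copalol; 24 Meldrum's acid (2,2-dimethyl-1,3-dioxane-4,6-dione)
Product: 25 3-{[(5R,9R,10R,13E)-labda-8(17),13-dien-15-yl]oxy}-3-oxopropanoic acid (target)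
Conditions: toluene, 90 °C
Reagents that add atoms: none
Why: Thermal acylative ring-opening of Meldrum's acid by the primary alcohol with loss of acetone should give the malonic half-ester directly, below the temperature at which it decarboxylates.

**Compound list**

1 | geranyl acetate, (2E)-3,7-dimethylocta-2,6-dien-1-yl acetate | CC(=O)OC/C=C(\C)CCC=C(C)C | starting material
2 | (R)-6,7-epoxygeranyl acetate, (2E)-5-[(2R)-3,3-dimethyloxiran-2-yl]-3-methylpent-2-en-1-yl acetate | CC1(C)O[C@@H]1CC/C(C)=C/COC(C)=O | intermediate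
3 | (R)-6,7-epoxygeraniol, (2E)-5-[(2R)-3,3-dimethyloxiran-2-yl]-3-methylpent-2-en-1-ol | CC1(C)O[C@@H]1CC/C(C)=C/CO | intermediate
4 | (R)-6,7-epoxygeranyl methanesulfonate | CC1(C)O[C@@H]1CC/C(C)=C/COS(C)(=O)=O | intermediate
5 | (R)-6,7-epoxygeranyl bromide, (3R)-3-[(3E)-5-bromo-3-methylpent-3-en-1-yl]-2,2-dimethyloxirane | CC1(C)O[C@@H]1CC/C(C)=C/CBr | intermediate
6 | ethyl (triphenylphosphoranylidene)acetate | CCOC(=O)C=P(c1ccccc1)(c1ccccc1)c1ccccc1 | starting material
7 | (iodomethyl)trimethylsilane | C[Si](C)(C)CI | starting material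
8 | [1-ethoxy-1-oxo-3-(trimethylsilyl)propan-2-yl]triphenylphosphonium iodide | CCOC(=O)C(C[Si](C)(C)C)[P+](c1ccccc1)(c1ccccc1)c1ccccc1.[I-] | intermediate
9 | ethyl 2-(triphenylphosphoranylidene)-3-(trimethylsilyl)propanoate | CCOC(=O)C(C[Si](C)(C)C)=P(c1ccccc1)(c1ccccc1)c1ccccc1 | intermediate
10 | geraniol, (2E)-3,7-dimethylocta-2,6-dien-1-ol | CC(C)=CCC/C(C)=C/CO | starting material
11 | geranyl tert-butyldiphenylsilyl ether | CC(C)=CCC/C(C)=C/CO[Si](c1ccccc1)(c1ccccc1)C(C)(C)C | intermediate
12 | tert-butyl{[(2E)-5-(3,3-dimethyloxiran-2-yl)-3-methylpent-2-en-1-yl]oxy}diphenylsilane (racemic at the oxirane CH) | CC1(C)OC1CC/C(C)=C/CO[Si](c1ccccc1)(c1ccccc1)C(C)(C)C | intermediate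
13 | (4E)-6-[(tert-butyldiphenylsilyl)oxy]-4-methylhex-4-enal | O=CCC/C(C)=C/CO[Si](c1ccccc1)(c1ccccc1)C(C)(C)C | intermediate
14 | ethyl (2Z,6E)-8-[(tert-butyldiphenylsilyl)oxy]-6-methyl-2-[(trimethylsilyl)methyl]octa-2,6-dienoate (CH2SiMe3 cis to the chain) | CCOC(=O)/C(C[Si](C)(C)C)=C/CC/C(C)=C/CO[Si](c1ccccc1)(c1ccccc1)C(C)(C)C | intermediate
15 | (2Z,6E)-8-[(tert-butyldiphenylsilyl)oxy]-6-methyl-2-[(trimethylsilyl)methyl]octa-2,6-dien-1-ol | OC/C(C[Si](C)(C)C)=C/CC/C(C)=C/CO[Si](c1ccccc1)(c1ccccc1)C(C)(C)C | intermediate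
16 | (2Z,6E)-8-[(tert-butyldiphenylsilyl)oxy]-6-methyl-2-[(trimethylsilyl)methyl]octa-2,6-dien-1-yl methanesulfonate | CS(=O)(=O)OC/C(C[Si](C)(C)C)=C/CC/C(C)=C/CO[Si](c1ccccc1)(c1ccccc1)C(C)(C)C | intermediate
17 | tert-butyl{[(2E,6E)-8-chloro-3-methyl-7-[(trimethylsilyl)methyl]octa-2,6-dien-1-yl]oxy}diphenylsilane (CH2SiMe3 cis to the chain) | ClC/C(C[Si](C)(C)C)=C/CC/C(C)=C/CO[Si](c1ccccc1)(c1ccccc1)C(C)(C)C | intermediate
18 | allylbarium chloride derived from 17 (barium on the former CH2Cl carbon) | Cl[Ba]C/C(C[Si](C)(C)C)=C/CC/C(C)=C/CO[Si](c1ccccc1)(c1ccccc1)C(C)(C)C | intermediate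
19 | tert-butyl{[(2E,6Z,10E)-13-[(2R)-3,3-dimethyloxiran-2-yl]-3,11-dimethyl-7-[(trimethylsilyl)methyl]trideca-2,6,10-trien-1-yl]oxy}diphenylsilane | CC1(C)O[C@@H]1CC/C(C)=C/CC/C(C[Si](C)(C)C)=C/CC/C(C)=C/CO[Si](c1ccccc1)(c1ccccc1)C(C)(C)C | intermediate
20 | (3R,5S,9R,10S,13E)-15-[(tert-butyldiphenylsilyl)oxy]labda-8(17),13-dien-3-ol (trans-decalin, equatorial 3-OH cis to the C10 methyl, side chain equatorial) | C=C1CC[C@@H]2C(C)(C)[C@H](O)CC[C@@]2(C)[C@@H]1CC/C(C)=C/CO[Si](c1ccccc1)(c1ccccc1)C(C)(C)C | intermediate
21 | O-[(3R,5S,9R,10S,13E)-15-[(tert-butyldiphenylsilyl)oxy]labda-8(17),13-dien-3-yl] 1H-imidazole-1-carbothioate | C=C1CC[C@@H]2C(C)(C)[C@H](OC(=S)n3ccnc3)CC[C@@]2(C)[C@@H]1CC/C(C)=C/CO[Si](c1ccccc1)(c1ccccc1)C(C)(C)C | intermediate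
22 | tert-butyl{[(5R,9R,10R,13E)-labda-8(17),13-dien-15-yl]oxy}diphenylsilane | C=C1CC[C@@H]2C(C)(C)CCC[C@@]2(C)[C@@H]1CC/C(C)=C/CO[Si](c1ccccc1)(c1ccccc1)C(C)(C)C | intermediate
23 | ent-copalol, (5R,9R,10R,13E)-labda-8(17),13-dien-15-ol | C=C1CC[C@@H]2C(C)(C)CCC[C@@]2(C)[C@@H]1CC/C(C)=C/CO | intermediate
24 | Meldrum's acid, 2,2-dimethyl-1,3-dioxane-4,6-dione | CC1(C)OC(=O)CC(=O)O1 | starting material
25 | 3-{[(5R,9R,10R,13E)-labda-8(17),13-dien-15-yl]oxy}-3-oxopropanoic acid | C=C1CC[C@@H]2C(C)(C)CCC[C@@]2(C)[C@@H]1CC/C(C)=C/COC(=O)CC(=O)O | target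

**Step count**

Total: 16 steps. Longest linear sequence: 12 steps (steps 5 to 16, from geraniol 10); steps 1 to 3 and step 4 are side branches.

**Steps most likely to fail, with fallbacks**

Step 12 (key cyclisation). What may go wrong: the cationic cascade stops after ring A, the activated epoxide collapses by hydride shift to a ketone, or the allylsilane is protodesilylated before ring B closes. The fallback closes the same C4–C5 and C9–C10 bonds by a radical instead of a cationic cascade and builds the side-chain alkene afterwards; it sets out from bromide 5 and comes back at 20.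
- Commercial 6-methylhept-5-en-2-one is protected (ethylene glycol, TsOH cat., benzene, reflux) as the ketal 2-methyl-2-(4-methylpent-3-en-1-yl)-1,3-dioxolane F1.
- F1 is oxidised at the E-methyl group (SeO2 cat., t-BuOOH, CH2Cl2, rt) to the (E)-allylic alcohol F2 and chlorinated (PPh3, CCl4, reflux; Appel reaction) to the (E)-allylic chloride F3.
- Its allylbarium chloride F4 (activated Ba as in step 11, THF, −78 °C) is coupled with 5 to the epoxy diene ketal F5.
- Cp2TiCl (trivalent titanium, made in the flask from Cp2TiCl2 and Mn dust, THF, rt) should open the epoxide homolytically. The tertiary C4 radical closes ring A at C5 and the C10 radical closes ring B at C9 (both 6-endo, chair-like). The C8 radical is trapped by a second titanium centre and eliminated toward the methyl group, giving the exocyclic alkene of the bicyclic hydroxy ketal F6 under the same control by the epoxide centre.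
- Ketal hydrolysis (pyridinium p-toluenesulfonate, acetone/H2O, 50 °C) gives the hydroxy ketone F7.
- Horner–Wadsworth–Emmons olefination ((EtO)2P(O)CH2CO2Et, NaH, THF, 0 °C to rt) gives the (13E)-enoate F8; the minor Z isomer is to be removed by chromatography.
- i-Bu2AlH (CH2Cl2, −78 °C) gives the diol F9, and silylation of the primary allylic hydroxyl only (TBDPSCl, imidazole, CH2Cl2, 0 °C) returns to 20.

Step 11 (allylbarium coupling). What may go wrong: loss of α-regioselectivity or of double-bond geometry in the allylbarium reagent, Wurtz-type homocoupling, or reduction of the bromide. The fallback uses a sulfone-stabilised carbanion in place of the allylmetal; it sets out from 5 and 17 and comes back at 19.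
- Bromide 5 is converted (PhSO2Na, DMF, rt) into (R)-6,7-epoxygeranyl phenyl sulfone F10.
- Its lithium salt (n-BuLi, THF, −78 °C) is alkylated by chloride 17 (THF/DMPU, −78 to −20 °C) to the C6-phenylsulfonyl derivative of 19, sulfone F11 (both epimers at C6).
- Buffered reductive desulfonylation (Na/Hg amalgam with 6% Na, Na2HPO4, MeOH/THF, −20 °C), which should leave the epoxide, the allylsilane and the silyl ether alone, gives 19.

Step 8 (Wittig olefination). What may go wrong: slow reaction of the hindered ylide and incomplete geometric control, giving the allylsilane isomer that would lead to the C9 epimer. The fallback sets the geometry by anti-carbometalation of an alkyne instead of by olefination; it sets out from 13 and comes back at 15.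
- Corey–Fuchs homologation of 13 (CBr4, PPh3, Zn, CH2Cl2; then n-BuLi, THF, −78 °C, and (CH2O)n) gives the dibromoalkene F12 and then the propargylic alcohol F13.
- Copper-catalysed anti-carbomagnesiation (Me3SiCH2MgCl, CuI cat., Et2O/THF, 0 °C to rt, then aq. NH4Cl), directed by the magnesium alkoxide, should place the silylmethyl group on the alkyne carbon next to the carbinol and the hydrogen trans to it, which is the geometry of 15.

**Further compounds**

F1 | step 12 | 2-methyl-2-(4-methylpent-3-en-1-yl)-1,3-dioxolane | CC(C)=CCCC1(C)OCCO1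
F2 | step 12 | (2E)-2-methyl-5-(2-methyl-1,3-dioxolan-2-yl)pent-2-en-1-ol | OC/C(C)=C/CCC1(C)OCCO1
F3 | step 12 | 2-[(3E)-5-chloro-4-methylpent-3-en-1-yl]-2-methyl-1,3-dioxolane | ClC/C(C)=C/CCC1(C)OCCO1
F4 | step 12 | allylbarium chloride derived from F3 | Cl[Ba]C/C(C)=C/CCC1(C)OCCO1
F5 | step 12 | (3R)-3-[(3E,7E)-3,7-dimethyl-10-(2-methyl-1,3-dioxolan-2-yl)deca-3,7-dien-1-yl]-2,2-dimethyloxirane | CC1(C)O[C@@H]1CC/C(C)=C/CC/C(C)=C/CCC1(C)OCCO1
F6 | step 12 | (3R,5S,9R,10S)-13,13-(ethylenedioxy)-14,15-dinorlabd-8(17)-en-3-ol | C=C1CC[C@@H]2C(C)(C)[C@H](O)CC[C@@]2(C)[C@@H]1CCC1(C)OCCO1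
F7 | step 12 | (3R,5S,9R,10S)-3-hydroxy-14,15-dinorlabd-8(17)-en-13-one | C=C1CC[C@@H]2C(C)(C)[C@H](O)CC[C@@]2(C)[C@@H]1CCC(C)=O
F8 | step 12 | ethyl (3R,5S,9R,10S,13E)-3-hydroxylabda-8(17),13-dien-15-oate | C=C1CC[C@@H]2C(C)(C)[C@H](O)CC[C@@]2(C)[C@@H]1CC/C(C)=C/C(=O)OCC
F9 | step 12 | (3R,5S,9R,10S,13E)-labda-8(17),13-diene-3,15-diol | C=C1CC[C@@H]2C(C)(C)[C@H](O)CC[C@@]2(C)[C@@H]1CC/C(C)=C/CO
F10 | step 11 | (3R)-2,2-dimethyl-3-[(3E)-3-methyl-5-(phenylsulfonyl)pent-3-en-1-yl]oxirane | CC1(C)O[C@@H]1CC/C(C)=C/CS(=O)(=O)c1ccccc1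
F11 | step 11 | C6-phenylsulfonyl derivative of 19 (both epimers at the sulfonyl carbon) | CC1(C)O[C@@H]1CC/C(C)=C/C(S(=O)(=O)c1ccccc1)C/C(C[Si](C)(C)C)=C/CC/C(C)=C/CO[Si](c1ccccc1)(c1ccccc1)C(C)(C)C
F12 | step 8 | tert-butyl{[(2E)-7,7-dibromo-3-methylhepta-2,6-dien-1-yl]oxy}diphenylsilane | BrC(Br)=CCC/C(C)=C/CO[Si](c1ccccc1)(c1ccccc1)C(C)(C)C
F13 | step 8 | (6E)-8-[(tert-butyldiphenylsilyl)oxy]-6-methyloct-6-en-2-yn-1-ol | OCC#CCC/C(C)=C/CO[Si](c1ccccc1)(c1ccccc1)C(C)(C)C
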